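**Retrosynthetic overview**
1. The target has the (R) configuration. It comes from cleavage of an aryl acetate, preceded by oxidative demethylation of ring B (the 5,8-dimethoxy ring) of a 4-acetoxy-1,5,8-trimethoxynaphthalene. The acetate marks the future OH and shuts ring A off from oxidation.
2. The side chain comes from Steglich acylation with 3-methylbut-2-enoic acid, preceded by cross-metathesis (allyl to prenyl). The key C–C bond is made by asymmetric allylboration of a 2-naphthaldehyde.
3. The aldehyde comes from ethyl 1,4-dihydroxy-5,8-dimethoxy-2-naphthoate. The ester-chelated 1-OH and the free 4-OH are told apart: 4-O-TIPS first, 1-O-Me second.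
4. The naphthoate comes from para-oxidation of the 4-naphthol made by Stobbe condensation and cyclisation of 2,5-dimethoxybenzaldehyde with diethyl succinate.
5. Ring order: ring B is bought as the dimethoxybenzene, ring A is built onto it, and ring B becomes the quinone only at the end.

Assumption: (+)-B-allyldiisopinocampheylborane, derived from (−)-α-pinene, is bought as its 1 M pentane solution and counted as a starting material.

**Route**

Step 1
Reactants: 1 2,5-dimethoxybenzaldehyde; 2 diethyl succinate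
Product: 4 (E)-4-(2,5-dimethoxyphenyl)-3-(ethoxycarbonyl)but-3-enoic acid, via paraconic lactone 3 (not isolated)
Conditions: KOtBu, t-BuOH, reflux, 3 h; then aq. HCl
Reagents that add atoms: none
Why: In this Stobbe condensation the succinate enolate adds aldol-fashion to the aldehyde, the alkoxide lactonises to 3, and irreversible base-induced ring opening gives the (E)-half-ester, whose CH2CO2H arm lies cis to the aryl ring as the next ring closure requires.

Step 2
Reactants: 4 (E)-4-(2,5-dimethoxyphenyl)-3-(ethoxycarbonyl)but-3-enoic acid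
Product: 7 ethyl 4-acetoxy-5,8-dimethoxy-2-naphthoate, via mixed acetic anhydride 5 (not isolated), via free naphthol 6 (not isolated)
Conditions: Ac2O, NaOAc, 140 °C, 3 h
Reagents that add atoms: acetic anhydride, CC(=O)OC(C)=O
Why: Mixed-anhydride activation, intramolecular Friedel–Crafts-type acylation at the only free ortho carbon (activated by the adjacent OMe), enolisation and in situ O-acetylation make up the standard second half of the Stobbe naphthalene synthesis.

Step 3
Reactants: 7 ethyl 4-acetoxy-5,8-dimethoxy-2-naphthoate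
Product: 6 ethyl 4-hydroxy-5,8-dimethoxy-2-naphthoate
Conditions: H2SO4 (cat.), EtOH, reflux, 3 h
Reagents that add atoms: none
Why: Acid-catalysed transesterification removes the unhindered aryl acetate, while exchange at the ethyl ester in ethanol is degenerate.

Step 4
Reactants: 6 ethyl 4-hydroxy-5,8-dimethoxy-2-naphthoate
Product: 9 ethyl 1,4-dihydroxy-5,8-dimethoxy-2-naphthoate, via quinone ester 8 (not isolated)
Conditions: (KSO3)2NO (2.5 equiv), aq. KH2PO4, acetone–H2O, rt; extract into EtOAc, then shake with aq. Na2S2O4, rt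
Reagents that add atoms: potassium nitrosodisulfonate, [K+].[K+].[O]N(S(=O)(=O)[O-])S(=O)(=O)[O-]
Why: The Teuber oxidation attacks only the free phenol and places the new oxygen on the open para carbon C1, and immediate dithionite reduction converts the electrophilic quinone ester into the stable chelated hydroquinone ester.

Step 5
Reactants: 9 ethyl 1,4-dihydroxy-5,8-dimethoxy-2-naphthoate
Product: 10 ethyl 1-hydroxy-5,8-dimethoxy-4-(triisopropylsilyloxy)-2-naphthoate
Conditions: TIPSCl (1.1 equiv), imidazole, DMF, 0 °C to rt, Ar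
Reagents that add atoms: triisopropylsilyl chloride, CC(C)[Si](Cl)(C(C)C)C(C)C
Why: This silylation is chemoselective because 1-OH is locked in a strong hydrogen bond to the ester carbonyl and is flanked on both sides, so the bulky silyl chloride reacts only at 4-OH.

Step 6
Reactants: 10 ethyl 1-hydroxy-5,8-dimethoxy-4-(triisopropylsilyloxy)-2-naphthoate
Product: 11 ethyl 1,5,8-trimethoxy-4-(triisopropylsilyloxy)-2-naphthoate
Conditions: MeI (5 equiv), K2CO3, acetone, reflux, 16 h, Ar
Reagents that add atoms: iodomethane, CI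
Why: This Williamson ether synthesis methylates the remaining chelated phenol, and anhydrous K2CO3 in acetone leaves the hindered aryl TIPS ether and the ethyl ester untouched.

Step 7
Reactants: 11 ethyl 1,5,8-trimethoxy-4-(triisopropylsilyloxy)-2-naphthoate
Product: 12 [1,5,8-trimethoxy-4-(triisopropylsilyloxy)naphthalen-2-yl]methanol
Conditions: LiAlH4, THF, 0 °C, 1 h; quench Na2SO4·10H2O
Reagents that add atoms: none
Why: Hydride reduction takes the ester to the benzylic alcohol, and the aryl methyl and TIPS ethers are inert to LiAlH4 at 0 °C.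

Step 8
Reactants: 12 [1,5,8-trimethoxy-4-(triisopropylsilyloxy)naphthalen-2-yl]methanol
Product: 13 1,5,8-trimethoxy-4-(triisopropylsilyloxy)-2-naphthaldehyde
Conditions: activated MnO2 (15 equiv), CH2Cl2, rt
Reagents that add atoms: none
Why: This heterogeneous oxidation is selective for benzylic alcohols and stops cleanly at the aldehyde.

Step 9
Reactants: 13 1,5,8-trimethoxy-4-(triisopropylsilyloxy)-2-naphthaldehyde; 14 (+)-B-allyldiisopinocampheylborane
Product: 16 (R)-1-[1,5,8-trimethoxy-4-(triisopropylsilyloxy)naphthalen-2-yl]but-3-en-1-ol, via borinic ester 15 (not isolated)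
Conditions: 14 (1.4 equiv), Et2O, −78 °C, 3 h; then NaBO3·4H2O, THF–H2O, rt
Reagents that add atoms: none
Why: In this Brown asymmetric allylboration (a carbonyl allylation through a closed chair transition state) the reagent from (−)-α-pinene delivers allyl to the Re face of aryl aldehydes, which sets the (R) carbinol centre (typically at least 90% ee), and the mild perborate work-up frees the alcohol without harming the TIPS ether.

Step 10
Reactants: 16 (R)-1-[1,5,8-trimethoxy-4-(triisopropylsilyloxy)naphthalen-2-yl]but-3-en-1-ol; 17 2-methylbut-2-ene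
Product: 18 (R)-4-methyl-1-[1,5,8-trimethoxy-4-(triisopropylsilyloxy)naphthalen-2-yl]pent-3-en-1-ol
Conditions: second-generation Grubbs catalyst RuCl2(=CHPh)(PCy3)(H2IMes) (5 mol %), CH2Cl2/17 (large excess), 40 °C, sealed, 12 h
Reagents that add atoms: none
Why: Olefin cross-metathesis of the terminal alkene with excess 2-methylbut-2-ene gives the trisubstituted prenyl alkene and leaves the stereocentre untouched.

Step 11
Reactants: 18 (R)-4-methyl-1-[1,5,8-trimethoxy-4-(triisopropylsilyloxy)naphthalen-2-yl]pent-3-en-1-ol; 19 3-methylbut-2-enoic acid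
Product: 21 (R)-4-methyl-1-[1,5,8-trimethoxy-4-(triisopropylsilyloxy)naphthalen-2-yl]pent-3-enyl 3-methylbut-2-enoate, via O-acylisourea 20 (not isolated)
Conditions: DCC (2 equiv), DMAP (0.3 equiv), CH2Cl2, 0 °C to rt
Reagents that add atoms: none
Why: Steglich esterification acylates at oxygen without breaking the carbinol C–O bond, so the configuration is retained, and the carbodiimide/DMAP conditions avoid the deconjugation seen when the acid chloride meets amine bases.

Step 12
Reactants: 21 (R)-4-methyl-1-[1,5,8-trimethoxy-4-(triisopropylsilyloxy)naphthalen-2-yl]pent-3-enyl 3-methylbut-2-enoate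
Product: 23 (R)-1-(4-acetoxy-1,5,8-trimethoxynaphthalen-2-yl)-4-methylpent-3-enyl 3-methylbut-2-enoate, via tetrabutylammonium naphtholate 22 (not isolated)
Conditions: Bu4NF (1.1 equiv), THF, 0 °C, 10 min, Ar; then Ac2O (3 equiv), 0 °C to rt
Reagents that add atoms: acetic anhydride, CC(=O)OC(C)=O
Why: In this one-pot desilylation and acetylation, fluoride cleaves the aryl Si–O bond within minutes and the naphtholate, which sits meta to the side chain and cannot expel the ester, is trapped at once, so an oxidisable donor group is exchanged for an electron-withdrawing acetate.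

Step 13
Reactants: 23 (R)-1-(4-acetoxy-1,5,8-trimethoxynaphthalen-2-yl)-4-methylpent-3-enyl 3-methylbut-2-enoate
Product: 24 (R)-1-(4-acetoxy-1-methoxy-5,8-dioxo-5,8-dihydronaphthalen-2-yl)-4-methylpent-3-enyl 3-methylbut-2-enoate
Conditions: (NH4)2Ce(NO3)6 (2.5 equiv), MeCN–H2O 4:1, 0 °C, 15 min
Reagents that add atoms: water, O
Why: In this oxidative demethylation by tetravalent cerium only ring B is still a 1,4-dimethoxyarene, ring A being deactivated by the acetate and lacking a second alkoxy leaving group, so water attacks C5 and C8 and the quinone forms in ring B alone while the alkene, both esters and the stereocentre survive the short cold reaction.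

Step 14
Reactants: 24 (R)-1-(4-acetoxy-1-methoxy-5,8-dioxo-5,8-dihydronaphthalen-2-yl)-4-methylpent-3-enyl 3-methylbut-2-enoate
Product: 25 (R)-1-(4-hydroxy-1-methoxy-5,8-dioxo-5,8-dihydronaphthalen-2-yl)-4-methylpent-3-enyl 3-methylbut-2-enoate (CNP0130192.1)
Conditions: K2CO3 (1.0 equiv), MeOH, 0 °C, 10 min, Ar; then 0.5 M HCl
Reagents that add atoms: none
Why: This methanolysis (transesterification) is chemoselective because the acetate of an acidic peri-carbonyl naphthol is an activated ester that cleaves far faster than the hindered, conjugated secondary ester, and the naphtholate formed deactivates the quinone toward conjugate addition until the acid quench.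

**Compound list**
1 | 2,5-dimethoxybenzaldehyde | COc1ccc(OC)c(C=O)c1 | starting material
2 | diethyl succinate | CCOC(=O)CCC(=O)OCC | starting material
3 | ethyl 2-(2,5-dimethoxyphenyl)-5-oxooxolane-3-carboxylate (racemic diastereomer mixture, not isolated) | CCOC(=O)C1CC(=O)OC1c1cc(OC)ccc1OC | intermediate
4 | (E)-4-(2,5-dimethoxyphenyl)-3-(ethoxycarbonyl)but-3-enoic acid | CCOC(=O)/C(CC(=O)O)=C/c1cc(OC)ccc1OC | intermediate
5 | acetic (E)-4-(2,5-dimethoxyphenyl)-3-(ethoxycarbonyl)but-3-enoic anhydride (not isolated) | CCOC(=O)/C(CC(=O)OC(C)=O)=C/c1cc(OC)ccc1OC | intermediate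
6 | ethyl 4-hydroxy-5,8-dimethoxy-2-naphthoate | CCOC(=O)c1cc(O)c2c(OC)ccc(OC)c2c1 | intermediate
7 | ethyl 4-acetoxy-5,8-dimethoxy-2-naphthoate | CCOC(=O)c1cc(OC(C)=O)c2c(OC)ccc(OC)c2c1 | intermediate
8 | ethyl 5,8-dimethoxy-1,4-dioxo-1,4-dihydronaphthalene-2-carboxylate (not isolated) | CCOC(=O)C1=CC(=O)c2c(OC)ccc(OC)c2C1=O | intermediate
9 | ethyl 1,4-dihydroxy-5,8-dimethoxy-2-naphthoate | CCOC(=O)c1cc(O)c2c(OC)ccc(OC)c2c1O | intermediate
10 | ethyl 1-hydroxy-5,8-dimethoxy-4-(triisopropylsilyloxy)-2-naphthoate | CCOC(=O)c1cc(O[Si](C(C)C)(C(C)C)C(C)C)c2c(OC)ccc(OC)c2c1O | intermediate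
11 | ethyl 1,5,8-trimethoxy-4-(triisopropylsilyloxy)-2-naphthoate | CCOC(=O)c1cc(O[Si](C(C)C)(C(C)C)C(C)C)c2c(OC)ccc(OC)c2c1OC | intermediate
12 | [1,5,8-trimethoxy-4-(triisopropylsilyloxy)naphthalen-2-yl]methanol | OCc1cc(O[Si](C(C)C)(C(C)C)C(C)C)c2c(OC)ccc(OC)c2c1OC | intermediate
13 | 1,5,8-trimethoxy-4-(triisopropylsilyloxy)-2-naphthaldehyde | O=Cc1cc(O[Si](C(C)C)(C(C)C)C(C)C)c2c(OC)ccc(OC)c2c1OC | intermediate
14 | (+)-B-allyldiisopinocampheylborane (from (−)-α-pinene) | C=CCB([C@H]1C[C@H]2C[C@@H]([C@@H]1C)C2(C)C)[C@H]1C[C@H]2C[C@@H]([C@@H]1C)C2(C)C | starting material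
15 | diisopinocampheylborinic ester of 16 (not isolated) | C=CC[C@@H](OB([C@H]1C[C@H]2C[C@@H]([C@@H]1C)C2(C)C)[C@H]1C[C@H]2C[C@@H]([C@@H]1C)C2(C)C)c1cc(O[Si](C(C)C)(C(C)C)C(C)C)c2c(OC)ccc(OC)c2c1OC | intermediate
16 | (R)-1-[1,5,8-trimethoxy-4-(triisopropylsilyloxy)naphthalen-2-yl]but-3-en-1-ol | C=CC[C@@H](O)c1cc(O[Si](C(C)C)(C(C)C)C(C)C)c2c(OC)ccc(OC)c2c1OC | intermediate
17 | 2-methylbut-2-ene | CC=C(C)C | starting material
18 | (R)-4-methyl-1-[1,5,8-trimethoxy-4-(triisopropylsilyloxy)naphthalen-2-yl]pent-3-en-1-ol | CC(C)=CC[C@@H](O)c1cc(O[Si](C(C)C)(C(C)C)C(C)C)c2c(OC)ccc(OC)c2c1OC | intermediate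
19 | 3-methylbut-2-enoic acid | CC(C)=CC(=O)O | starting material
20 | N,N'-dicyclohexyl-O-(3-methylbut-2-enoyl)isourea (not isolated) | CC(C)=CC(=O)OC(=NC1CCCCC1)NC1CCCCC1 | intermediate
21 | (R)-4-methyl-1-[1,5,8-trimethoxy-4-(triisopropylsilyloxy)naphthalen-2-yl]pent-3-enyl 3-methylbut-2-enoate | CC(C)=CC[C@@H](OC(=O)C=C(C)C)c1cc(O[Si](C(C)C)(C(C)C)C(C)C)c2c(OC)ccc(OC)c2c1OC | intermediate
22 | tetrabutylammonium 4,5,8-trimethoxy-3-[(R)-4-methyl-1-(3-methylbut-2-enoyloxy)pent-3-enyl]naphthalen-1-olate (not isolated) | CC(C)=CC[C@@H](OC(=O)C=C(C)C)c1cc([O-])c2c(OC)ccc(OC)c2c1OC.CCCC[N+](CCCC)(CCCC)CCCC | intermediate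
23 | (R)-1-(4-acetoxy-1,5,8-trimethoxynaphthalen-2-yl)-4-methylpent-3-enyl 3-methylbut-2-enoate | CC(C)=CC[C@@H](OC(=O)C=C(C)C)c1cc(OC(C)=O)c2c(OC)ccc(OC)c2c1OC | intermediate
24 | (R)-1-(4-acetoxy-1-methoxy-5,8-dioxo-5,8-dihydronaphthalen-2-yl)-4-methylpent-3-enyl 3-methylbut-2-enoate | COc1c([C@@H](CC=C(C)C)OC(=O)C=C(C)C)cc(OC(C)=O)c2c1C(=O)C=CC2=O | intermediate
25 | (R)-1-(4-hydroxy-1-methoxy-5,8-dioxo-5,8-dihydronaphthalen-2-yl)-4-methylpent-3-enyl 3-methylbut-2-enoate | COc1c([C@@H](CC=C(C)C)OC(=O)C=C(C)C)cc(O)c2c1C(=O)C=CC2=O | target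

**Step count**
Total steps: 14. Longest linear sequence: 14 (from 1 to 25).

**Three steps most likely to fail**

Step 4 (Teuber oxidation and dithionite reduction).
- Risk: the para carbon is crowded by the ester and the peri OMe, so some ortho-quinone may form. The quinone ester 8 may also pick up water before it is reduced.
- Fallback: it sets out from 6 and comes back at 11, replacing steps 4 to 6. Naphthol 6 is oxidised with PhI(OAc)2 (2.2 equiv) in MeOH at 0 °C. Methanol adds twice at the para carbon and gives the quinone monoketal ethyl 1,1,5,8-tetramethoxy-4-oxo-1,4-dihydronaphthalene-2-carboxylate F1. Reductive aromatisation with Zn in AcOH–THF expels one methoxy group and gives ethyl 4-hydroxy-1,5,8-trimethoxy-2-naphthoate F2. In F2 the 1-OMe is already in place and only 4-OH is free. TIPSCl and imidazole in DMF then give 11, so no selective protection is needed.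

Step 9 (asymmetric allylboration).
- Risk: the ee may be insufficient on this electron-rich, ortho-substituted aldehyde.
- Fallback: it sets out from 13 and comes back at 18, moving stereocontrol from C–C bond formation to a ketone reduction. Aldehyde 13 is allylated with CH2=CHCH2MgBr in THF at −78 °C to give racemic 1-[1,5,8-trimethoxy-4-(triisopropylsilyloxy)naphthalen-2-yl]but-3-en-1-ol F3. Cross-metathesis with 17 as in step 10 gives racemic 4-methyl-1-[1,5,8-trimethoxy-4-(triisopropylsilyloxy)naphthalen-2-yl]pent-3-en-1-ol F4. Dess–Martin periodinane in CH2Cl2 gives the ketone 4-methyl-1-[1,5,8-trimethoxy-4-(triisopropylsilyloxy)naphthalen-2-yl]pent-3-en-1-one F5. Reduction with (+)-B-chlorodiisopinocampheylborane (THF, −25 °C, diethanolamine work-up) turns aryl alkyl ketones into the (R) carbinols and gives 18.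

Step 14 (deacetylation on the quinone).
- Risk: methoxide may add to the unsubstituted quinone C=C, or part of the side-chain ester may be lost.
- Fallback: it sets out from 21 and comes back at 25, replacing steps 12 to 14 and avoiding any base on the quinone. Silyl ether 21 is oxidised directly with (NH4)2Ce(NO3)6 in MeCN–H2O at 0 °C. The bulky TIPS group and the acyloxyalkyl substituent steer attack to ring B, and any isomeric quinone is removed by chromatography. The product is (R)-1-[1-methoxy-5,8-dioxo-4-(triisopropylsilyloxy)-5,8-dihydronaphthalen-2-yl]-4-methylpent-3-enyl 3-methylbut-2-enoate F6. Et3N·3HF in MeCN at 0 °C then removes the labile peri-silyl ether under non-basic conditions and gives 25.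

**Further compounds**
F1 | step 4 | ethyl 1,1,5,8-tetramethoxy-4-oxo-1,4-dihydronaphthalene-2-carboxylate | CCOC(=O)C1=CC(=O)c2c(OC)ccc(OC)c2C1(OC)OC
F2 | step 4 | ethyl 4-hydroxy-1,5,8-trimethoxy-2-naphthoate | CCOC(=O)c1cc(O)c2c(OC)ccc(OC)c2c1OC
F3 | step 9 | racemic 1-[1,5,8-trimethoxy-4-(triisopropylsilyloxy)naphthalen-2-yl]but-3-en-1-ol | C=CCC(O)c1cc(O[Si](C(C)C)(C(C)C)C(C)C)c2c(OC)ccc(OC)c2c1OC
F4 | step 9 | racemic 4-methyl-1-[1,5,8-trimethoxy-4-(triisopropylsilyloxy)naphthalen-2-yl]pent-3-en-1-ol | CC(C)=CCC(O)c1cc(O[Si](C(C)C)(C(C)C)C(C)C)c2c(OC)ccc(OC)c2c1OC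
F5 | step 9 | 4-methyl-1-[1,5,8-trimethoxy-4-(triisopropylsilyloxy)naphthalen-2-yl]pent-3-en-1-one | CC(C)=CCC(=O)c1cc(O[Si](C(C)C)(C(C)C)C(C)C)c2c(OC)ccc(OC)c2c1OC
F6 | step 14 | (R)-1-[1-methoxy-5,8-dioxo-4-(triisopropylsilyloxy)-5,8-dihydronaphthalen-2-yl]-4-methylpent-3-enyl 3-methylbut-2-enoate | COc1c([C@@H](CC=C(C)C)OC(=O)C=C(C)C)cc(O[Si](C(C)C)(C(C)C)C(C)C)c2c1C(=O)C=CC2=O
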